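**Compound numbers used throughout** (full names and SMILES are in the list after the steps): 1 bromo aldehyde, 2 borinate ester, 3 homoallylic alcohol, 4 bis-borane adduct, 5 diol, 6 open-chain hydroxy aldehyde, 7 lactol, 8 naphthol, 9 2-aryl oxolane, 10 ortho-quinone methide, 11 bromo tetralin, 12 target.

Atom numbering: the tetralin of 12 is C1 (carbinol), C2, C3, C4 (diarylmethine), C4a, C5 (methoxy) to C8, C8a; ring A is its benzene ring and ring B its saturated ring. The naphthol is C1' (hydroxyl), C2' (bonded to C4) to C8' (methoxy).

## Analysis of the target

Target 12 is a tetralin with a secondary benzylic hydroxyl at C1, a methoxy group at C5 and, on C4, a 1-hydroxy-8-methoxynaphthalen-2-yl group attached through C2'. Its two stereocentres, C1 (S) and C4 (R), are trans across ring B and are separated by the C2 and C3 methylenes, so neither can steer the other through a neighbouring-group effect. Each benzylic substituent has a peri neighbour (the C5 methoxy group for C4, the C8 position for C1), which makes the half-chair of ring B prefer them pseudoaxial. The sensitive groups are the free, electron-rich naphthol with its peri methoxy group (oxidisable), the doubly benzylic C4–H, and the C1 carbinol, which can eliminate to a dihydronaphthalene or be hydrogenolysed. The hard part is C4: a diarylmethine wedged between two ortho-oxygenated aryl groups, to be set relative to a remote centre, with its ring-A bond at the carbon ortho to methoxy rather than at the electronically preferred para carbon. The feature on which the plan rests is that C4 bears one hydrogen and two electron-rich aryl carbons, C2' (ortho to the naphthol hydroxyl) and C4a (ortho to the C5 methoxy group), which is the pattern left when an aldehyde carbon has been attacked by two arenes. Because C1, four carbons away, carries oxygen, that aldehyde and the C1 hydroxyl together are a five-membered lactol, so ring B becomes the product of one lactol and one naphthol.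

## Retrosynthetic reasoning

**12 back to 11 (no skeletal bond cut; a bromo substituent is added at C8).** C8 is para to the C5 methoxy group and is the second position ortho to C8a. If it were free during ring closure, the arene would close there and give the 7-methoxy isomer. A bromo substituent at C8 blocks this and also presses the C1 hydroxyl into the pseudoaxial position. The forward step must cleave the aryl C–Br bond without touching the benzylic C1–O bond.

**11 back to 7 and 8 (C4–C4a and C4–C2' cut).** Both bonds to C4 are cut because C4 is at the aldehyde oxidation level and both aryl partners are activated at exactly the carbons that must bond: C2' ortho to the free hydroxyl of 8, C4a ortho to methoxy. This makes two skeletal bonds, ring B and the C4 stereocentre in one operation from a commercial, unprotected naphthol. Forward, a chiral Brønsted acid must ionise lactol 7, direct 8 to react at C2' to give 9, reopen 9 to quinone methide 10, and let C4a close ring B with the trans relation to C1. A cut at C1–C8a or C3–C4 instead would leave the crowded diarylmethine to be made by an intermolecular reaction and would not use the lactol relationship.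

**7 back to 5 (oxidation level at C4 adjusted).** Lactol 7 is the ring form of hydroxy aldehyde 6, which comes from diol 5 by oxidation of the primary hydroxyl only. Forward, the oxidant must discriminate primary from secondary benzylic hydroxyl and stop before the lactone.

**5 back to 3 (C4–O bond cut).** The primary hydroxyl is the anti-Markovnikov hydration product of the terminal alkene of 3. This lets the four-carbon chain come from an allyl group.

**3 back to 1 (C1–C2 bond cut).** Allyl transfer to aldehyde 1 forms the chain and the C1 stereocentre in one step under reagent control. Aldehyde 1 is commercial and already has formyl, bromo and methoxy groups in the pattern of ring A with C8 blocked. C1 is the only centre that needs an external chiral reagent; C4 is derived from it.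

## Alternatives that were turned down

**Alternative 1: homoenolate annulation onto a naphthol quinone methide.**
- Disconnection: C3–C4 is cut and C1–C8a is left for a later closure.
- Forward: sulfone A1 (one step from 8, the matching bromo methoxy benzaldehyde and an arenesulfinic acid) loses sulfinate under a carbonate base to give the naphthol-derived ortho-quinone methide. The homoenolate formed from acrolein A2 and a chiral triazolium-derived carbene adds through C3 to the methide carbon C4, and the acyl azolium is captured by the naphthoxide to give seven-membered lactone A3. Bromine–lithium exchange at the future C8a and Parham-type acylation by the aryl ester would give tetralone A4, and a ketone reduction would finish.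
- For it: annulations of this type are established for ortho-quinone methides with β-aryl enals, C4 is set under catalyst control, the bromine is a working handle rather than a spectator, and the sequence is about four steps, one fewer than the chosen route.
- Against it for 12: A2 has no β-substituent, so its homoenolate is less stabilised and the enal tends to polymerise under carbene and base. The stereocentre must be created on the methide carbon alone, three atoms from where the catalyst is bound, and that carbon carries a 2,6-disubstituted aryl group twisted out of plane that shields both faces from an intermolecular nucleophile. C1 would be set last by reduction of A4 under 1,4-induction from the C4 aryl group, which has no dependable bias toward trans.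
- Comparison: on step count and on catalyst control of C4 this alternative is the stronger. The chosen route offers a C1 centre set first by a dependable reagent-controlled reaction, a trans relation that follows from the conformation of the ring being closed, and C4–aryl bonds made under hydrogen-bond delivery or intramolecularly rather than by a hindered intermolecular conjugate addition.

**Alternative 2: rhodium hydroacylation closing ring B at the carbonyl.**
- Disconnection: C1–C2 is cut.
- Forward: aldehyde A5, with a cationic monovalent rhodium catalyst carrying a bulky chiral bisphosphine, undergoes aldehyde C–H oxidative addition, anti-Markovnikov insertion of the C2–C3 alkene and reductive elimination to tetralone A6.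
- For it: the closure is atom-economical, takes place far from the congested C4, needs no blocking group because the regiochemistry on ring A is fixed in the substrate, and has precedent for ortho-allylbenzaldehydes.
- Against it for 12: the step creates no stereocentre. C4 is already stereogenic in A5, so the chiral ligand could at best resolve a racemate, and a separate enantioselective construction of a diaryl(vinyl)methane on a 1,2,3-trisubstituted benzaldehyde is needed. The C4–H of A5 is doubly benzylic and allylic, and rhodium hydride-mediated migration of the alkene into conjugation, a known competitor in this reaction class, would erase the centre; decarbonylation is a further drain. C1 must then be set by reduction of A6 with the same uncertain 1,4-induction as in alternative 1, and the acetal on the naphthol must be removed under acid next to a benzylic alcohol. The count is about eight steps.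
- Comparison: this plan is stronger on regiochemical certainty at ring A and on atom economy of the ring closure. The chosen route is about three steps shorter, needs no protecting group, and derives C4 from C1 instead of needing two independent asymmetric operations.

**Alternative 3: stereoinvertive nickel arylation closing ring B at C4.**
- Disconnection: C4–C4a is cut.
- Forward: in bis-pivalate A7 a zerovalent nickel catalyst inserts into the naphthylic C4–O bond with inversion, the boronate at C4a transmetalates within the molecule, and reductive elimination gives A8. The C1 pivalate, on a plain benzene ring, is not activated.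
- For it: the closure is stereospecific, so C4 follows from a carbinol that a reliable enantioselective ketone reduction can set, and both centres are controlled individually. On predictability of the C4 configuration this is the strongest of the plans, stronger than the chosen one. Regiochemistry is defined by the position of boron, and the selectivity between the two benzylic esters follows from the need for an extended π system.
- Against it for 12: the boronate of A7 is flanked by methoxy and the side chain, so transmetalation is slow and protodeboronation competes. The reacting pivalate is ortho to the protected naphthol oxygen. Ring-forming versions of this coupling have little precedent, and β-hydride elimination toward C3 would give a styrene. Building A7 needs two aryl ketone reductions, two acylations, a borylation and a protection, and A8 still needs pivalate and acetal removal, so the count is at least nine steps.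
- Comparison: the chosen route is about half the length, uses the free naphthol hydroxyl as the activating group rather than masking it, and confines its uncertainty to one step that has a stepwise fallback.

Key step: step 4

Assumption: the (R) enantiomer of the phosphoric acid is taken as the one matched with the (5S) lactol; this cannot be derived from a model, and the substrate's own bias toward the trans product is expected with either enantiomer.

## Route

Step 1
Reactants: 1 2-bromo-5-methoxybenzaldehyde
Product: 3 (1S)-1-(2-bromo-5-methoxyphenyl)but-3-en-1-ol, via diisopinocampheylborinate ester 2 (not isolated)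
Conditions: (−)-Ipc2B(allyl) (1.2 equiv, salt-free, 1 M in pentane), Et2O, −78 °C; then 3 M NaOH, 30% H2O2, 0 °C → rt
Reagents that add atoms: (−)-B-allyldiisopinocampheylborane, allylbis[(1R,2S,3R,5R)-2,6,6-trimethylbicyclo[3.1.1]heptan-3-yl]borane, C=CCB([C@@H]1C[C@@H]2C[C@H]([C@H]1C)C2(C)C)[C@@H]1C[C@@H]2C[C@H]([C@H]1C)C2(C)C
Why: Brown allylboration through a chair Zimmerman–Traxler transition state; the reagent derived from (+)-α-pinene delivers allyl to the Si face of aryl aldehydes, which gives the S carbinol that becomes C1. The aryl bromide is inert at −78 °C and to the alkaline peroxide work-up that cleaves borinate 2.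

Step 2
Reactants: 3 (1S)-1-(2-bromo-5-methoxyphenyl)but-3-en-1-ol
Product: 5 (1S)-1-(2-bromo-5-methoxyphenyl)butane-1,4-diol, via bis(9-borabicyclononyl) adduct 4 (not isolated)
Conditions: 9-BBN-H (2.3 equiv), THF, 0 °C → rt; then 3 M NaOH, 30% H2O2, 0 °C → rt
Reagents that add atoms: hydrogen peroxide, OO
Why: Hydroboration–oxidation; one equivalent of the borane is taken up by the hydroxyl, the second places boron on the terminal carbon of the alkene (anti-Markovnikov), and oxidation with retention gives the primary alcohol. The carbinol centre is not involved and the aryl bromide does not react with the dialkylborane.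

Step 3
Reactants: 5 (1S)-1-(2-bromo-5-methoxyphenyl)butane-1,4-diol
Product: 7 (5S)-5-(2-bromo-5-methoxyphenyl)oxolan-2-ol (mixture of anomers), via open-chain hydroxy aldehyde 6 (not isolated)
Conditions: TEMPO (10 mol %), PhI(OAc)2 (1.1 equiv), CH2Cl2, 0 °C → rt
Reagents that add atoms: none
Why: Nitroxyl-catalysed (oxoammonium) oxidation, which takes the unhindered primary alcohol much faster than the secondary benzylic one next to the ortho bromine; aldehyde 6 closes at once to the five-membered lactol, and the limited charge of oxidant is meant to stop it there. The anomeric centre is of no consequence because it becomes planar in step 4.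

Step 4
Reactants: 7 (5S)-5-(2-bromo-5-methoxyphenyl)oxolan-2-ol; 8 8-methoxynaphthalen-1-ol
Product: 11 (1S,4R)-8-bromo-4-(1-hydroxy-8-methoxynaphthalen-2-yl)-5-methoxy-1,2,3,4-tetrahydronaphthalen-1-ol, via 2-aryl oxolane 9 (not isolated), via ortho-quinone methide 10 (not isolated)
Conditions: (R)-3,3'-bis(2,4,6-triisopropylphenyl)-1,1'-binaphthyl-2,2'-diyl hydrogen phosphate (10 mol %), 5 Å MS, toluene (0.02 M), 7 (1.2 equiv), 8 added over 6 h at rt, then 50 °C
Reagents that add atoms: none
Why: Proposed new method: the acid ionises lactol 7 to a cyclic oxocarbenium phosphate at C4, and naphthol 8, held through its hydroxyl on the phosphate, attacks with C2' (C4–C2') to give 9; protonation of the ring oxygen of 9 then breaks the C4–O bond with push from the naphthol oxygen to give 10, whose C4a, ortho to methoxy, adds to the methide carbon (C4–C4a) before rearomatisation to 11. The closest known reaction types are phosphoric acid-catalysed ortho Friedel–Crafts reactions of naphthols, aryl C-glycoside formation from lactol-derived donors and naphthols, arylation of ortho-quinone methides released from ortho-hydroxybenzyl alcohols, and the acid-induced conversion of 2,5-diaryltetrahydrofurans into 1-aryltetralins; their union in one catalytic operation on a free lactol is not known. Ring B closes in a six-membered Friedel–Crafts mode that is 6-exo-trig at the methide carbon C4. C4 is the only new stereocentre; it is planar in 10, so both C2 epimers of 9 converge, and its configuration is set in the cyclisation by the C1 centre, because a half-chair with the C1 hydroxyl pseudoaxial (away from the peri bromine) and the forming C4–naphthyl bond pseudoaxial (away from the peri methoxy group) leads to the 1,4-trans product, a bias the chiral phosphate bound at the quinone methide oxygen is chosen to reinforce. C1 itself is not at risk, since ring A offers a cation at C1 only a meta methoxy group and an ortho bromine, so the C1–O bond does not ionise and re-addition of the C1 hydroxyl to C4 merely regenerates 9. Ortho rather than para attack on 8 rests on hydrogen-bond delivery, closure at C4a rather than C8 on the bromine block, and cyclisation rather than capture of 10 by a second molecule of 8 on slow addition and high dilution.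

Step 5
Reactants: 11 (1S,4R)-8-bromo-4-(1-hydroxy-8-methoxynaphthalen-2-yl)-5-methoxy-1,2,3,4-tetrahydronaphthalen-1-ol
Product: 12 (1S,4R)-4-(1-hydroxy-8-methoxynaphthalen-2-yl)-5-methoxy-1,2,3,4-tetrahydronaphthalen-1-ol
Conditions: Pd/C (10 wt% palladium on carbon), HCO2NH4 (5 equiv), MeOH, rt
Reagents that add atoms: none
Why: Catalytic transfer hydrogenolysis of the aryl C–Br bond; the ammonia released buffers the hydrogen bromide, so the C1 carbinol, which has no para or ortho donor, should be neither ionised nor hydrogenolysed. No stereocentre is touched.

## Compound list

1 | 2-bromo-5-methoxybenzaldehyde | COc1ccc(Br)c(C=O)c1 | starting material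
2 | (1S)-1-(2-bromo-5-methoxyphenyl)but-3-en-1-yl bis[(1R,2S,3R,5R)-2,6,6-trimethylbicyclo[3.1.1]heptan-3-yl]borinate | C=CC[C@H](OB([C@@H]1C[C@@H]2C[C@H]([C@H]1C)C2(C)C)[C@@H]1C[C@@H]2C[C@H]([C@H]1C)C2(C)C)c1cc(OC)ccc1Br | intermediate
3 | (1S)-1-(2-bromo-5-methoxyphenyl)but-3-en-1-ol | C=CC[C@H](O)c1cc(OC)ccc1Br | intermediate
4 | 9-[(4S)-4-(2-bromo-5-methoxyphenyl)-4-(9-borabicyclo[3.3.1]nonan-9-yloxy)butyl]-9-borabicyclo[3.3.1]nonane | COc1ccc(Br)c(c1)[C@H](CCCB1C2CCCC1CCC2)OB1C2CCCC1CCC2 | intermediate
5 | (1S)-1-(2-bromo-5-methoxyphenyl)butane-1,4-diol | OCCC[C@H](O)c1cc(OC)ccc1Br | intermediate
6 | (4S)-4-(2-bromo-5-methoxyphenyl)-4-hydroxybutanal | O=CCC[C@H](O)c1cc(OC)ccc1Br | intermediate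
7 | (5S)-5-(2-bromo-5-methoxyphenyl)oxolan-2-ol (mixture of anomers) | OC1CC[C@H](O1)c1cc(OC)ccc1Br | intermediate
8 | 8-methoxynaphthalen-1-ol | COc1cccc2cccc(O)c12 | starting material
9 | 2-[(5S)-5-(2-bromo-5-methoxyphenyl)oxolan-2-yl]-8-methoxynaphthalen-1-ol (both epimers at C2 of the oxolane) | COc1ccc(Br)c(c1)[C@@H]1CCC(O1)c1ccc2cccc(OC)c2c1O | intermediate
10 | 2-[(4S)-4-(2-bromo-5-methoxyphenyl)-4-hydroxybutylidene]-8-methoxynaphthalen-1(2H)-one | COc1ccc(Br)c(c1)[C@@H](O)CCC=C1C=Cc2cccc(OC)c2C1=O | intermediate
11 | (1S,4R)-8-bromo-4-(1-hydroxy-8-methoxynaphthalen-2-yl)-5-methoxy-1,2,3,4-tetrahydronaphthalen-1-ol | COc1ccc(Br)c2c1[C@@H](c1ccc3cccc(OC)c3c1O)CC[C@@H]2O | intermediate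
12 | (1S,4R)-4-(1-hydroxy-8-methoxynaphthalen-2-yl)-5-methoxy-1,2,3,4-tetrahydronaphthalen-1-ol | COc1cccc2c1[C@@H](c1ccc3cccc(OC)c3c1O)CC[C@@H]2O | target

## Step count and least certain steps

Total step count: 5. Longest linear sequence: 5 steps (1 to 12); naphthol 8 enters at step 4.

**Step 4 (key step).** The most likely failure is capture of the quinone methide by a second molecule of the naphthol instead of ring closure, because ring A is only a moderately nucleophilic bromoanisole while the naphthol is a strong π-nucleophile. Two further failure modes are possible: the reaction may stall at the oxolane stage if the phosphoric acid is too weak to reopen the ring, and the first arylation may leak to the para position of the naphthol, whose hydroxyl is already engaged in an internal hydrogen bond to the peri methoxy group. Drain of the quinone methide into its styrene tautomer is also possible but should be reversible under acid. The fallback separates the cascade into two known operations. It sets out from 7: acetylation (Ac2O, pyridine, DMAP, CH2Cl2) gives (5S)-5-(2-bromo-5-methoxyphenyl)oxolan-2-yl acetate F1, which is coupled with 8 under BF3·OEt2 (CH2Cl2, −40 → 0 °C) in the manner of an aryl C-glycoside synthesis, with ortho delivery by Fries-type oxygen-to-carbon shift, and 9 is isolated. Purified 9, now free of naphthol, is then treated with catalytic TfOH in (CF3)2CHOH/CH2Cl2 at 0 °C, the acid-induced diaryl-oxolane-to-aryltetralin ring closure, and the route is rejoined at 11. C4 is again set under control of C1.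

**Step 3.** The likely failure is over-oxidation, because the lactol hydroxyl is itself a substrate for the oxoammonium salt, so some material may run on to the lactone while diol remains. The fallback sets out from 5 and oxidises on purpose to the higher level: TEMPO with excess PhI(OAc)2 (3 equiv) gives (5S)-5-(2-bromo-5-methoxyphenyl)oxolan-2-one F2, and i-Bu2AlH (1.1 equiv, CH2Cl2, −78 °C) reduces it to the lactol, rejoining the route at 7.

**Step 1.** The likely failure is incomplete facial selectivity, because the ortho bromine crowds the chair transition state; since C4 is derived from C1, any enantiomeric impurity is carried to the end. The fallback sets the centre by ketone reduction instead and sets out from 1. Addition of CH2=CHCH2CH2MgBr (THF, 0 °C) gives racemic 1-(2-bromo-5-methoxyphenyl)pent-4-en-1-ol F3, Dess–Martin oxidation gives 1-(2-bromo-5-methoxyphenyl)pent-4-en-1-one F4, and Corey–Bakshi–Shibata reduction with (R)-2-methyl-CBS-oxazaborolidine and catecholborane (toluene, −78 °C, chosen so that the alkene is not hydroborated) gives (1S)-1-(2-bromo-5-methoxyphenyl)pent-4-en-1-ol F5. Ozonolysis (O3, CH2Cl2/MeOH, −78 °C; Me2S) cleaves the alkene to 6, which closes to the lactol, and the route is rejoined at 7.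

**Step 5.** The likely failure is cleavage of the benzylic C1–O bond on the palladium surface alongside the C–Br bond, or slow debromination because the bromine is flanked by the C1 carbinol. The fallback replaces hydrogenolysis by bromine–lithium exchange and sets out from 11: n-BuLi (3.5 equiv, THF, −78 °C; the first two equivalents deprotonate the hydroxyls) followed by a MeOH quench replaces bromine by hydrogen and arrives at 12. No compound outside the numbered list is made in this fallback.

## Further compounds

F1 | step 4 | (5S)-5-(2-bromo-5-methoxyphenyl)oxolan-2-yl acetate (mixture of anomers) | CC(=O)OC1CC[C@H](O1)c1cc(OC)ccc1Br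
F2 | step 3 | (5S)-5-(2-bromo-5-methoxyphenyl)oxolan-2-one | O=C1CC[C@H](O1)c1cc(OC)ccc1Br
F3 | step 1 | 1-(2-bromo-5-methoxyphenyl)pent-4-en-1-ol (racemic) | C=CCCC(O)c1cc(OC)ccc1Br
F4 | step 1 | 1-(2-bromo-5-methoxyphenyl)pent-4-en-1-one | C=CCCC(=O)c1cc(OC)ccc1Br
F5 | step 1 | (1S)-1-(2-bromo-5-methoxyphenyl)pent-4-en-1-ol | C=CCC[C@H](O)c1cc(OC)ccc1Br
F0 | step 5 | none | none
A1 | alternative 1 | 2-[(2-bromo-6-methoxyphenyl)(4-methylbenzenesulfonyl)methyl]-8-methoxynaphthalen-1-ol (racemic) | COc1cccc(Br)c1C(c1ccc2cccc(OC)c2c1O)S(=O)(=O)c1ccc(C)cc1
A2 | alternative 1 | acrolein (prop-2-enal) | C=CC=O
A3 | alternative 1 | (5R)-5-(2-bromo-6-methoxyphenyl)-11-methoxy-4,5-dihydronaphtho[1,2-b]oxepin-2(3H)-one | COc1cccc(Br)c1[C@@H]1CCC(=O)Oc2c1ccc1cccc(OC)c21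
A4 | alternative 1 | (4R)-4-(1-hydroxy-8-methoxynaphthalen-2-yl)-5-methoxy-3,4-dihydronaphthalen-1(2H)-one | COc1cccc2c1[C@@H](c1ccc3cccc(OC)c3c1O)CCC2=O
A5 | alternative 2 | 3-methoxy-2-{(1R)-1-[8-methoxy-1-(methoxymethoxy)naphthalen-2-yl]prop-2-en-1-yl}benzaldehyde | COc1cccc(C=O)c1[C@H](C=C)c1ccc2cccc(OC)c2c1OCOC
A6 | alternative 2 | (4R)-5-methoxy-4-[8-methoxy-1-(methoxymethoxy)naphthalen-2-yl]-3,4-dihydronaphthalen-1(2H)-one | COc1cccc2c1[C@@H](c1ccc3cccc(OC)c3c1OCOC)CCC2=O
A7 | alternative 3 | (1S,4S)-1-[3-methoxy-2-(4,4,5,5-tetramethyl-1,3,2-dioxaborolan-2-yl)phenyl]-4-[8-methoxy-1-(methoxymethoxy)naphthalen-2-yl]butane-1,4-diyl bis(2,2-dimethylpropanoate) | COc1cccc([C@H](CC[C@H](OC(=O)C(C)(C)C)c2ccc3cccc(OC)c3c2OCOC)OC(=O)C(C)(C)C)c1B1OC(C)(C)C(C)(C)O1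
A8 | alternative 3 | (1S,4R)-5-methoxy-4-[8-methoxy-1-(methoxymethoxy)naphthalen-2-yl]-1,2,3,4-tetrahydronaphthalen-1-yl 2,2-dimethylpropanoate | COc1cccc2c1[C@@H](c1ccc3cccc(OC)c3c1OCOC)CC[C@@H]2OC(=O)C(C)(C)C
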